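Remark on the chemistry: the target is achiral. Coumarin locants (O1, C2, C3, C4, C4a, C5 to C8, C8a) are used for the corresponding atoms of all precursors. The one transient stereocentre (the quaternary ring carbon of 14, the future C4a) forms as a racemate and is destroyed in the same step.

## Structural features

The target is a 3-arylcoumarin in which a benzene ring (ring A) is fused through C4a–C8a to an α-pyranone (ring C) and a 2,4-dihydroxyphenyl ring (ring B) is attached to C3 by a single C–C bond. Ring A is a pentasubstituted phloroglucinol whose three oxygens are all different: the lactone oxygen O1 on C8a, a methyl ether on C5 and a free hydroxyl on C7; C6 is its only C–H. C8, between the oxygens of C7 and C8a, carries a 2-methylbut-3-en-2-yl (reversed prenyl) group through a quaternary carbon. The molecule has no stereocentre, so no neighbouring stereocentres have to be related. The fragile groups are the C7 phenol next to the tert-allyl group (it adds to the alkene under acid, and the unit rearranges at high temperature), the terminal alkene (which rules out hydrogenolysis), the lactone (opened by strong base) and the electron-rich phenols (easily oxidised). The real difficulty is to place a quaternary carbon regiospecifically on the most crowded position of an electron-rich arene while the three ring-A oxygens stay differentiated; attaching ring B and closing ring C are routine by comparison. The key step exploits the fact that C8 and C8a with their substituents (tert-alkyl, oxygen) map onto a heteroatom-substituted alkyne, while C7(O), C6(H), C5(OMe) and C4a (bearing C4) map onto a 3-methoxycyclobutenone with a one-carbon substituent on its C2. Ring A can therefore be built de novo with all five substituents in place.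

## Logic of the disconnections

**24 to 23.** No skeletal bond is cut; the three phenolic O–H bonds are traced back to O-acetyl groups. The condensation that builds ring C runs in an acetylating medium and esterifies every phenol anyway, so the triester is the natural penultimate compound. Nothing is gained in skeleton, but 23 is non-polar and no longer oxidation-prone. The forward step must cleave three aryl esters without acid (the C7 hydroxyl would add to the neighbouring alkene) and without lasting damage to the lactone.

**23 to 19 and 20.** The cuts are C3=C4 and O1–C2. This splits the molecule into the ring-A salicylaldehyde 19 and the ring-B arylacetic acid 20, which is commercial. The problem shrinks to one pentasubstituted benzaldehyde. The forward step needs an aldol condensation on an electron-rich, doubly ortho-substituted aldehyde and lactonisation through a hindered phenol oxygen.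

**19 to 18 to 17.** No C–C bond is cut. The O–Si bond on C8a and the oxidation level of C4 are adjusted. Oxidation is placed before desilylation so that a free hydroxymethyl group never sits on a ring with two free phenols. The gain is that 17 carries each oxygen in a distinct form: free at C7, triisopropylsilyl at C8a, methyl at C5, tert-butyldimethylsilyl at the benzylic position. The forward oxidation must act only at the benzylic CH2, which the para hydroxyl on C7 makes possible.

**17 to 12 and 5.** The cuts are C7–C8 and C4a–C8a, with C6–C7 opened and closed again on the way. This is the only cut that removes the quaternary-carbon problem, because the hindered group arrives on an alkyne carbon and not by substitution on the arene. Ring A is reduced to the four-membered ring 12 and the acyclic alkyne 5. The forward step needs one regiochemical outcome in the union of the two partners and must tolerate an isolated vinyl group.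

**12 to 11.** The cuts are the bonds C5–C6 and C4a–C7 of the four-membered ring (a [2+2] retron). The ring falls apart into 11, which carries C4, C4a and C5, and a two-carbon C=C=O unit made in the flask, which supplies C6 and C7. The forward step needs the alkyne carbon remote from the methoxy group to bond to the carbonyl carbon of that unit.

**11 to 6.** The cuts are C4–C4a (an alkynyl anion plus a one-carbon aldehyde), the O–Si bond and the C5–O bond (an alkoxide onto a chloroalkyne). This reduces the ynol ether to the two-carbon chlorocarbon 6 and three one-unit reagents. The forward sequence has to run in one flask so that no hazardous or labile intermediate is isolated.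

**5 to 2 to 1.** The cuts are the C8–C8a bond and the bond from C8 to the quaternary carbon (made by 1,2-shift). This traces the ynol silyl ether to an ester with one carbon fewer and a one-carbon carbenoid, and 2 comes from 1 by esterification. The forward step needs a non-enolisable ester, which 2 is, and silylation on oxygen.

## Other disconnections considered

**Alternative 1:** The cut takes out C8a–O1, C4a–C4, C3–C4 and O1–C2 together. It leads to an aryne precursor, 5-(benzyloxy)-3-methoxy-2-(trimethylsilyl)phenyl trifluoromethanesulfonate (A2), DMF as the source of C4, and methyl [2,4-bis(methoxymethoxy)phenyl]acetate (A3). Their union would give the protected coumarin A1, which has no substituent on C8.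

- **Forward reaction:** fluoride (CsF) would release the aryne from A2. The DMF oxygen would add to the aryne carbon remote from the methoxy group, the adduct would open to an ortho-quinone methide, and the enolate of A3 would add and lactonise with loss of dimethylamine to give 7-(benzyloxy)-3-[2,4-bis(methoxymethoxy)phenyl]-5-methoxy-2H-chromen-2-one (A1).
- **In favour:** four bonds form in one flask at modest temperature, the methoxy group of A2 steers the aryne addition in the needed sense, and neither CO nor strong acid is involved.
- **Against:** A1 has no substituent on C8. Debenzylation, O-prenylation and an aromatic Claisen rearrangement would still be needed, with C6 competing against C8 at high temperature, and then acidic removal of the methoxymethyl groups beside the acid-sensitive tert-allyl phenol. A2 also requires regiodefined functionalisation of a phloroglucinol diether with three similar positions. The enolate of A3 is a less acidic partner than the 1,3-dicarbonyl compounds usual in this coupling.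
- **Comparison on structure:** the route through A1 leaves the central difficulty (the quaternary carbon on C8) to a late step, whereas the chosen plan settles it while ring A forms.
- **Comparison on mechanism:** a polar aryne cascade is milder than a pericyclic cascade at 110 °C, and on that point it is the better. In regiochemical predictability the two are equal, since both rely on polarisation of a triple bond by an oxygen substituent. The pyranone assembly that gives A1 is more convergent than the condensation-plus-deacetylation pair of the chosen plan.
- **Comparison on step economy:** the synthesis of A2 and the longer exit from A1 should make this route longer overall.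

**Alternative 2:** The cut is C4a–C4 and O1–C2. It gives the symmetric 5-methoxy-2-(2-methylbut-3-en-2-yl)benzene-1,3-diol (A5) and ethyl 2-[2,4-bis(benzyloxy)phenyl]-3-(dimethylamino)prop-2-enoate (A6). Their union would give A4, the dibenzyl ether of the target.

- **Forward reaction:** heating A5 with A6 in acetic acid. The resorcinol carbon would attack the enamine carbon with loss of dimethylamine and the neighbouring hydroxyl would lactonise, giving 3-[2,4-bis(benzyloxy)phenyl]-7-hydroxy-5-methoxy-8-(2-methylbut-3-en-2-yl)-2H-chromen-2-one (A4).
- **In favour:** this is the most convergent plan. The C8 substituent and the C5 methoxy group of A4 are present before the coupling, and the two reactive positions of A5 are equivalent, so only one regioisomer can form.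
- **Against:** A5 is itself the hard problem. A tertiary allyl group cannot be put directly between two hydroxyls, and a Claisen route from a mono-prenyl ether of the parent resorcinol that lacks the C2 substituent must choose between two ortho positions. Hot acetic acid with a free phenol ortho to the tert-allyl group invites cyclisation onto the alkene or loss of the tert-alkyl group from the very electron-rich ring. The benzyl ethers of A4 cannot be removed by hydrogenolysis without saturating the vinyl group, and Lewis-acid debenzylation threatens the same phenol.
- **Comparison on structure:** the plan uses symmetry and not ring construction, and so moves the C8 problem into the preparation of A5.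
- **Comparison on mechanism:** an acid-mediated condensation stands against a neutral thermal cascade. The chosen plan keeps acid away from the tert-allyl phenol throughout.
- **Comparison on step economy:** with A5 in hand, A4 would be one step away and the route would be the shorter one, which is a point in its favour. The condensation that gives A4 is the equal of the chosen condensation in reliability. The protecting-group exit from A4 is the weaker.

**Alternative 3:** The cut is C2–C3 and C2–O1, with the carbonyl carbon excised as CO. It leads to (E)-2-{2-[2,4-bis(methoxymethoxy)phenyl]ethenyl}-3-methoxy-5-[(3-methylbut-2-en-1-yl)oxy]phenol (A8), which would be carbonylated to the prenyl ether A7.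

- **Forward reaction:** Pd(OAc)2 with benzoquinone under CO. The phenoxide of A8 would bind divalent palladium, the alkenyl C–H syn to the phenol (on the carbon bearing ring B) would be palladated, CO would insert and C–O bond formation would release 3-[2,4-bis(methoxymethoxy)phenyl]-5-methoxy-7-[(3-methylbut-2-en-1-yl)oxy]-2H-chromen-2-one (A7). The zerovalent palladium would be reoxidised by the quinone.
- **In favour:** A8 is available from a Wittig or Heck union of two simple aromatics, the carbonyl carbon comes from CO so no arylacetic acid is needed, the metal is catalytic, and the E geometry places the C–H bond correctly.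
- **Against:** toxic CO is required. The prenyl ether of A8 is an allyl aryl ether that zerovalent palladium can ionise, and its alkene competes for the electrophilic metal. The electron-rich phenol meets an oxidant. After A7 the Claisen rearrangement (C6 against C8) and the acidic removal of the methoxymethyl groups remain.
- **Comparison on structure:** like alternative 1 (whose product A1 would reach A7 after two more operations), the plan postpones C8 to a late sigmatropic step.
- **Comparison on mechanism:** catalytic C–H carbonylation is more atom-economic than a stoichiometric anhydride condensation, and on that point it is the better. It is less safe and its chemoselectivity is less certain.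
- **Comparison on step economy:** the step count to A7 is comparable to the chosen route up to 19, but more steps follow, so there is no overall advantage.

Key step: step 5

## Route

Step 1
Reactants: 1 2,2-dimethylbut-3-enoic acid
Product: 2 methyl 2,2-dimethylbut-3-enoate
Conditions: MeI, K2CO3, DMF, 20 °C
Reagents that add atoms: iodomethane, CI
Why: O-Alkylation of the carboxylate (SN2 at iodomethane) is indifferent to the quaternary α-carbon that slows Fischer esterification, and it keeps acid away from the allyl unit. The ester has no α-hydrogen and so cannot enolise in the next step.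

Step 2
Reactants: 2 methyl 2,2-dimethylbut-3-enoate
Product: 5 [(3,3-dimethylpent-4-en-1-yn-1-yl)oxy]tri(propan-2-yl)silane, via lithium dibromoenolate 3 (not isolated), via lithium ynolate 4 (not isolated)
Conditions: CH2Br2, lithium 2,2,6,6-tetramethylpiperidide, THF, −78 °C; LiN(SiMe3)2; n-BuLi, −78→20 °C; i-Pr3SiCl, −78→0 °C
Reagents that add atoms: dibromomethane, BrCBr; chlorotriisopropylsilane, CC(C)[Si](Cl)(C(C)C)C(C)C
Why: Kowalski ester homologation stopped at the ynolate: LiCHBr2 formed in the flask adds to the ester, the enolate 3 undergoes bromine–lithium exchange, and the carbenoid rearranges by 1,2-shift of the tertiary alkyl group to the ynolate 4. The bulky silyl chloride then reacts at oxygen to give the ynol silyl ether.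

Step 3
Reactants: 6 trichloroethylene
Product: 11 tert-butyl[(3-methoxyprop-2-yn-1-yl)oxy]dimethylsilane, via dichloroacetylene 7 (not isolated), via dichlorovinyl methyl ether 8 (not isolated), via lithium methoxyacetylide 9 (not isolated), via lithium propargylic alkoxide 10 (not isolated)
Conditions: KOMe, THF, −40→20 °C; n-BuLi (2.2 equiv), −78 °C; (CH2O)n, −78→20 °C; t-BuMe2SiCl, DMF, 0→20 °C
Reagents that add atoms: potassium methoxide, C[O-].[K+]; formaldehyde (as paraformaldehyde), C=O; tert-butylchlorodimethylsilane, CC(C)(C)[Si](C)(C)Cl
Why: Methoxide removes HCl from 6 and adds anti to the chloroalkyne 7 to give 8; butyllithium then effects elimination and chlorine–lithium exchange to the acetylide 9, which is hydroxymethylated and O-silylated in the same flask (acetylide addition to an aldehyde, silyl ether formation). Telescoping keeps the toxic and explosive 7 dilute, cold and immediately consumed, and avoids isolating the volatile 8 and the acid-labile free propargylic alcohol.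

Step 4
Reactants: 11 tert-butyl[(3-methoxyprop-2-yn-1-yl)oxy]dimethylsilane
Product: 12 2-({[tert-butyl(dimethyl)silyl]oxy}methyl)-3-methoxycyclobut-2-en-1-one
Conditions: AcCl (slow addition, 2–3 equiv), Et3N, Et2O, 0→20 °C
Reagents that add atoms: acetyl chloride, CC(=O)Cl
Why: Thermal [2+2] cycloaddition of ketene with an electron-rich ynol ether; the ketene is released slowly from the acid chloride and the amine, so no ketene gas is handled. The alkyne carbon remote from oxygen bonds to the ketene carbonyl carbon, which puts the silyloxymethyl group on C2 and the methoxy group on C3 of the cyclobutenone.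

Step 5
Reactants: 12 2-({[tert-butyl(dimethyl)silyl]oxy}methyl)-3-methoxycyclobut-2-en-1-one; 5 [(3,3-dimethylpent-4-en-1-yn-1-yl)oxy]tri(propan-2-yl)silane
Product: 17 4-({[tert-butyl(dimethyl)silyl]oxy}methyl)-5-methoxy-2-(2-methylbut-3-en-2-yl)-3-{[tri(propan-2-yl)silyl]oxy}phenol, via vinylketene 13 (not isolated), via 4-vinylcyclobutenone 14 (not isolated), via dienylketene 15 (not isolated), via cyclohexadienone 16 (not isolated)
Conditions: PhMe, 80→110 °C, sealed tube, Ar
Reagents that add atoms: none
Why: This is a Danheiser-type benzannulation in its siloxyalkyne form. Heat opens 12 by 4π electrocyclic cleavage of the bond between the carbonyl carbon and the ring CH2 (C7–C6) to the vinylketene 13, and the electron-rich alkyne 5 adds to the ketene C=C in a [2+2] cycloaddition to give the racemic 4-vinylcyclobutenone 14. A second 4π opening breaks the bond from the carbonyl carbon to the quaternary carbon (C7–C4a) and gives the dienylketene 15, which closes ring A by thermal disrotatory 6π electrocyclisation (re-forming C6–C7) to the dienone 16; enolisation then gives the aromatic phenol 17. In sum the two alkyne carbons are inserted as C8 and C8a, with new bonds C7–C8 and C4a–C8a. Regiochemistry is the one selectivity required: the silyloxy group polarises the alkyne so that the carbon carrying the tert-alkyl group is the nucleophilic end and bonds to the electrophilic ketene carbonyl carbon, which places the quaternary substituent on C8 beside the new C7 hydroxyl and the silyloxy group on C8a. No stereocentre survives, and because the opening of 14 is reversible only the dienylketene geometry that can cyclise is drained. Chemoselectivity rests on the large gap in nucleophilicity between the ynol ether and the isolated vinyl group of 5, and the hindered phenol of 17 is a poor trap for ketene intermediates.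

Step 6
Reactants: 17 4-({[tert-butyl(dimethyl)silyl]oxy}methyl)-5-methoxy-2-(2-methylbut-3-en-2-yl)-3-{[tri(propan-2-yl)silyl]oxy}phenol
Product: 18 4-hydroxy-6-methoxy-3-(2-methylbut-3-en-2-yl)-2-{[tri(propan-2-yl)silyl]oxy}benzaldehyde
Conditions: DDQ (1.1 equiv), CH2Cl2–pH 7 phosphate buffer, 0→20 °C
Reagents that add atoms: none
Why: DDQ oxidation of an electron-rich benzylic silyl ether: hydride abstraction from the benzylic CH2, assisted by the para hydroxyl on C7 and the two ortho oxygens, gives an O-silylated aldehyde cation (quinone methide type), and water takes the silyl group from oxygen, so the aldehyde keeps the benzylic oxygen and the silanol is set free. The aldehyde deactivates the ring against further oxidation, and the hindered aryl silyl ether and the isolated alkene do not react with DDQ.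

Step 7
Reactants: 18 4-hydroxy-6-methoxy-3-(2-methylbut-3-en-2-yl)-2-{[tri(propan-2-yl)silyl]oxy}benzaldehyde
Product: 19 2,4-dihydroxy-6-methoxy-3-(2-methylbut-3-en-2-yl)benzaldehyde
Conditions: Bu4NF, AcOH, THF, 0 °C
Reagents that add atoms: none
Why: Fluoride-mediated cleavage of an aryl silyl ether, made easy by the phenoxide leaving group activated by the ortho formyl group. Acetic acid buffers the phenoxide, so the aldehyde and the tert-allyl phenol are not exposed to strong base.

Step 8
Reactants: 19 2,4-dihydroxy-6-methoxy-3-(2-methylbut-3-en-2-yl)benzaldehyde; 20 (2,4-dihydroxyphenyl)acetic acid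
Product: 23 4-[7-(acetyloxy)-5-methoxy-8-(2-methylbut-3-en-2-yl)-2-oxo-2H-chromen-3-yl]-1,3-phenylene diacetate, via aldehyde diacetate 21 (not isolated), via mixed anhydride 22 (not isolated)
Conditions: Ac2O, Et3N, 110 °C
Reagents that add atoms: acetic anhydride, CC(=O)OC(C)=O
Why: Perkin–Oglialoro condensation: the phenols are acetylated in the flask (21), the arylacetic acid is activated as the mixed anhydride 22, and its enolate undergoes aldol condensation with the aldehyde; acyl transfer and lactonisation through the C8a oxygen then close the pyranone ring (C3=C4 and O1–C2). The acetylated C7 oxygen cannot add to the neighbouring alkene, and no acid stronger than acetic acid is present.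

Step 9
Reactants: 23 4-[7-(acetyloxy)-5-methoxy-8-(2-methylbut-3-en-2-yl)-2-oxo-2H-chromen-3-yl]-1,3-phenylene diacetate
Product: 24 3-(2,4-dihydroxyphenyl)-7-hydroxy-5-methoxy-8-(2-methylbut-3-en-2-yl)-2H-chromen-2-one
Conditions: K2CO3, MeOH, 0→20 °C; then aq. citric acid to pH 5
Reagents that add atoms: none
Why: Base-mediated methanolysis (transesterification) of the three aryl acetates, which is far faster than any attack on the methyl ether; a ring-opened cis-cinnamate, should it form, recloses on mild acidification. Strong acid is avoided because the free C7 hydroxyl would add to the tert-allyl double bond.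

## Compound list

1 | 2,2-dimethylbut-3-enoic acid | C=CC(C)(C)C(=O)O | starting material
2 | methyl 2,2-dimethylbut-3-enoate | C=CC(C)(C)C(=O)OC | intermediate
3 | lithium 1,1-dibromo-3,3-dimethylpenta-1,4-dien-2-olate | [Li+].[O-]C(=C(Br)Br)C(C)(C)C=C | intermediate
4 | lithium 3,3-dimethylpent-4-en-1-yn-1-olate | [Li+].[O-]C#CC(C)(C)C=C | intermediate
5 | [(3,3-dimethylpent-4-en-1-yn-1-yl)oxy]tri(propan-2-yl)silane | C=CC(C)(C)C#CO[Si](C(C)C)(C(C)C)C(C)C | intermediate
6 | trichloroethylene (1,1,2-trichloroethene) | ClC=C(Cl)Cl | starting material
7 | dichloroacetylene (1,2-dichloroethyne) | ClC#CCl | intermediate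
8 | (E)-1,2-dichloro-1-methoxyethene | CO/C(Cl)=C\Cl | intermediate
9 | lithium methoxyacetylide (lithium 2-methoxyethyn-1-ide) | [Li+].[C-]#COC | intermediate
10 | lithium 3-methoxyprop-2-yn-1-olate | [Li+].[O-]CC#COC | intermediate
11 | tert-butyl[(3-methoxyprop-2-yn-1-yl)oxy]dimethylsilane | COC#CCO[Si](C)(C)C(C)(C)C | intermediate
12 | 2-({[tert-butyl(dimethyl)silyl]oxy}methyl)-3-methoxycyclobut-2-en-1-one | COC1=C(CO[Si](C)(C)C(C)(C)C)C(=O)C1 | intermediate
13 | 2-({[tert-butyl(dimethyl)silyl]oxy}methyl)-3-methoxybuta-1,3-dien-1-one | C=C(OC)C(CO[Si](C)(C)C(C)(C)C)=C=O | intermediate
14 | 4-({[tert-butyl(dimethyl)silyl]oxy}methyl)-4-(1-methoxyethenyl)-2-(2-methylbut-3-en-2-yl)-3-{[tri(propan-2-yl)silyl]oxy}cyclobut-2-en-1-one (racemic) | C=CC(C)(C)C1=C(O[Si](C(C)C)(C(C)C)C(C)C)C(CO[Si](C)(C)C(C)(C)C)(C(=C)OC)C1=O | intermediate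
15 | (3E)-4-({[tert-butyl(dimethyl)silyl]oxy}methyl)-5-methoxy-2-(2-methylbut-3-en-2-yl)-3-{[tri(propan-2-yl)silyl]oxy}hexa-1,3,5-trien-1-one | O=C=C(C(C)(C)C=C)/C(O[Si](C(C)C)(C(C)C)C(C)C)=C(CO[Si](C)(C)C(C)(C)C)\C(=C)OC | intermediate
16 | 4-({[tert-butyl(dimethyl)silyl]oxy}methyl)-5-methoxy-2-(2-methylbut-3-en-2-yl)-3-{[tri(propan-2-yl)silyl]oxy}cyclohexa-2,4-dien-1-one | C=CC(C)(C)C1=C(O[Si](C(C)C)(C(C)C)C(C)C)C(CO[Si](C)(C)C(C)(C)C)=C(OC)CC1=O | intermediate
17 | 4-({[tert-butyl(dimethyl)silyl]oxy}methyl)-5-methoxy-2-(2-methylbut-3-en-2-yl)-3-{[tri(propan-2-yl)silyl]oxy}phenol | C=CC(C)(C)c1c(O)cc(OC)c(CO[Si](C)(C)C(C)(C)C)c1O[Si](C(C)C)(C(C)C)C(C)C | intermediate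
18 | 4-hydroxy-6-methoxy-3-(2-methylbut-3-en-2-yl)-2-{[tri(propan-2-yl)silyl]oxy}benzaldehyde | C=CC(C)(C)c1c(O)cc(OC)c(C=O)c1O[Si](C(C)C)(C(C)C)C(C)C | intermediate
19 | 2,4-dihydroxy-6-methoxy-3-(2-methylbut-3-en-2-yl)benzaldehyde | C=CC(C)(C)c1c(O)cc(OC)c(C=O)c1O | intermediate
20 | (2,4-dihydroxyphenyl)acetic acid | OC(=O)Cc1ccc(O)cc1O | starting material
21 | 4-formyl-5-methoxy-2-(2-methylbut-3-en-2-yl)-1,3-phenylene diacetate | C=CC(C)(C)c1c(OC(C)=O)cc(OC)c(C=O)c1OC(C)=O | intermediate
22 | acetic [2,4-bis(acetyloxy)phenyl]acetic anhydride | CC(=O)OC(=O)Cc1ccc(OC(C)=O)cc1OC(C)=O | intermediate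
23 | 4-[7-(acetyloxy)-5-methoxy-8-(2-methylbut-3-en-2-yl)-2-oxo-2H-chromen-3-yl]-1,3-phenylene diacetate | C=CC(C)(C)c1c(OC(C)=O)cc(OC)c2cc(-c3ccc(OC(C)=O)cc3OC(C)=O)c(=O)oc12 | intermediate
24 | 3-(2,4-dihydroxyphenyl)-7-hydroxy-5-methoxy-8-(2-methylbut-3-en-2-yl)-2H-chromen-2-one | C=CC(C)(C)c1c(O)cc(OC)c2cc(-c3ccc(O)cc3O)c(=O)oc12 | target

## Step count and least certain steps

Total step count: 9. Longest linear sequence: 7 steps (3, 4, 5, 6, 7, 8, 9 from 6, and equally 1, 2, 5, 6, 7, 8, 9 from 1).

**Step 5 (key step).** The most likely failure is a slow [2+2] union, because the reacting alkyne carbon carries a tertiary alkyl group. The vinylketene would then dimerise or polymerise, or the silyl group of 5 would migrate from oxygen to carbon at the temperature needed to open the donor-substituted cyclobutenone. Loss of the benzylic silyloxy group through a quinone methide at prolonged high temperature is a second concern. The fallback introduces the quaternary carbon by aromatic Claisen rearrangement; it sets out from 20 and comes back at 23. Commercial 2,4-dihydroxy-6-methoxybenzaldehyde F1 is alkylated at its non-chelated 4-hydroxyl (1-bromo-3-methylbut-2-ene, K2CO3, acetone) to 2-hydroxy-6-methoxy-4-[(3-methylbut-2-en-1-yl)oxy]benzaldehyde F2. Perkin–Oglialoro condensation of this aldehyde with 20 (Ac2O, Et3N, 110 °C) gives 4-{5-methoxy-7-[(3-methylbut-2-en-1-yl)oxy]-2-oxo-2H-chromen-3-yl}-1,3-phenylene diacetate F3. Heating this ether in N,N-diethylaniline with Ac2O and NaOAc at about 185 °C should effect the [3,3] shift to C8 and trap the liberated C7 phenol as its acetate, which is 23; step 9 then follows unchanged. This reserve path carries the competition of C6 with C8 and the high temperature that the main plan avoids.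

**Step 4.** Amine-catalysed oligomerisation of ketene may outrun the cycloaddition, and the ammonium salt may protonate the acid-sensitive ynol ether. The fallback sets out from 11 and comes back at 12. Dichloroketene (Cl3CCOCl, Zn/Cu couple, Et2O–DME), which is more electrophilic and does not need an amine, should add in the same sense to give 2-({[tert-butyl(dimethyl)silyl]oxy}methyl)-4,4-dichloro-3-methoxycyclobut-2-en-1-one F4. Zinc in AcOH–TMEDA–EtOH at 0 °C then removes both chlorines to give 12.

**Step 6.** Oxidative coupling or over-oxidation of the free, very electron-rich phenol may compete with benzylic hydride abstraction, and the reduced quinone may add to the quinone methide intermediate. The fallback separates deprotection from oxidation; it sets out from 17 and comes back at 18. HF·pyridine buffered with pyridine (THF, 0 °C) cleaves the alkyl silyl ether in preference to the aryl one and gives 4-(hydroxymethyl)-5-methoxy-2-(2-methylbut-3-en-2-yl)-3-{[tri(propan-2-yl)silyl]oxy}phenol F5. This alcohol is oxidised at once with MnO2 in CH2Cl2 to 18.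

**Step 8.** The arylacetic acid may lactonise onto its own ortho hydroxyl before it is acetylated, and the aldol step may be slow on an electron-rich aldehyde flanked by two substituents, so that decarboxylative side reactions take over at 110 °C. The fallback turns that lactonisation into the plan; it sets out from 20 and 19 and comes back at 24, with no acetate stage. Acid 20 is cyclised (cat. TsOH, toluene, removal of water) to 6-hydroxy-1-benzofuran-2(3H)-one F6. This lactone and 19 with Et3N in EtOH at 60 °C should undergo Knoevenagel condensation followed by translactonisation (the C8a phenoxide opens the five-membered lactone and closes the pyranone) to give 24 directly.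

**Step 2.** Addition of the dibromomethyl anion to the hindered ester may be incomplete, and silylation of the ynolate may go partly to carbon. The fallback makes the ynolate by oxidation of an acetylide; it sets out from 2 and comes back at 4. Ester 2 is reduced with i-Bu2AlH (CH2Cl2, −78 °C) to 2,2-dimethylbut-3-enal F7. Ohira–Bestmann homologation (dimethyl (1-diazo-2-oxopropyl)phosphonate, K2CO3, MeOH) gives 3,3-dimethylpent-4-en-1-yne F8, handled in solution because it is volatile. Deprotonation with n-BuLi and treatment with lithium tert-butyl peroxide (from t-BuOOH and LiN(SiMe3)2, THF, −78→0 °C) should give the ynolate 4, which is silylated as in step 2.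

## Further compounds

F1 | step 5 | 2,4-dihydroxy-6-methoxybenzaldehyde | COc1cc(O)cc(O)c1C=O
F2 | step 5 | 2-hydroxy-6-methoxy-4-[(3-methylbut-2-en-1-yl)oxy]benzaldehyde | COc1cc(OCC=C(C)C)cc(O)c1C=O
F3 | step 5 | 4-{5-methoxy-7-[(3-methylbut-2-en-1-yl)oxy]-2-oxo-2H-chromen-3-yl}-1,3-phenylene diacetate | COc1cc(OCC=C(C)C)cc2oc(=O)c(-c3ccc(OC(C)=O)cc3OC(C)=O)cc12
F4 | step 4 | 2-({[tert-butyl(dimethyl)silyl]oxy}methyl)-4,4-dichloro-3-methoxycyclobut-2-en-1-one | COC1=C(CO[Si](C)(C)C(C)(C)C)C(=O)C1(Cl)Cl
F5 | step 6 | 4-(hydroxymethyl)-5-methoxy-2-(2-methylbut-3-en-2-yl)-3-{[tri(propan-2-yl)silyl]oxy}phenol | C=CC(C)(C)c1c(O)cc(OC)c(CO)c1O[Si](C(C)C)(C(C)C)C(C)C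
F6 | step 8 | 6-hydroxy-1-benzofuran-2(3H)-one | O=C1Cc2ccc(O)cc2O1
F7 | step 2 | 2,2-dimethylbut-3-enal | C=CC(C)(C)C=O
F8 | step 2 | 3,3-dimethylpent-4-en-1-yne | C=CC(C)(C)C#C
A1 | alternative 1 | 7-(benzyloxy)-3-[2,4-bis(methoxymethoxy)phenyl]-5-methoxy-2H-chromen-2-one | COCOc1ccc(-c2cc3c(OC)cc(OCc4ccccc4)cc3oc2=O)c(OCOC)c1
A2 | alternative 1 | 5-(benzyloxy)-3-methoxy-2-(trimethylsilyl)phenyl trifluoromethanesulfonate | COc1cc(OCc2ccccc2)cc(OS(=O)(=O)C(F)(F)F)c1[Si](C)(C)C
A3 | alternative 1 | methyl [2,4-bis(methoxymethoxy)phenyl]acetate | COCOc1ccc(CC(=O)OC)c(OCOC)c1
A4 | alternative 2 | 3-[2,4-bis(benzyloxy)phenyl]-7-hydroxy-5-methoxy-8-(2-methylbut-3-en-2-yl)-2H-chromen-2-one | C=CC(C)(C)c1c(O)cc(OC)c2cc(-c3ccc(OCc4ccccc4)cc3OCc3ccccc3)c(=O)oc12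
A5 | alternative 2 | 5-methoxy-2-(2-methylbut-3-en-2-yl)benzene-1,3-diol | C=CC(C)(C)c1c(O)cc(OC)cc1O
A6 | alternative 2 | ethyl 2-[2,4-bis(benzyloxy)phenyl]-3-(dimethylamino)prop-2-enoate (enamine geometry not fixed) | CCOC(=O)C(=CN(C)C)c1ccc(OCc2ccccc2)cc1OCc1ccccc1
A7 | alternative 3 | 3-[2,4-bis(methoxymethoxy)phenyl]-5-methoxy-7-[(3-methylbut-2-en-1-yl)oxy]-2H-chromen-2-one | COCOc1ccc(-c2cc3c(OC)cc(OCC=C(C)C)cc3oc2=O)c(OCOC)c1
A8 | alternative 3 | (E)-2-{2-[2,4-bis(methoxymethoxy)phenyl]ethenyl}-3-methoxy-5-[(3-methylbut-2-en-1-yl)oxy]phenol | COCOc1ccc(/C=C/c2c(O)cc(OCC=C(C)C)cc2OC)c(OCOC)c1
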